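The route rests on disconnecting C4–C5. Ring B (C5–C10), whose C8 ketone lies para to the methyl-bearing quaternary C5 and whose C10 carries the C1–C4 chain, is treated as an oxidised para-cresol. A single hypervalent-iodine oxidative dearomatisation lets the C4 carbon of a tethered β-keto ester attack C5, closing ring A, creating the C5 quaternary and C4 centres and leaving the C6=C7/C9=C10 dienone around the C8 ketone. The precursor is phenol 17, methyl 5-{5-hydroxy-4-[(2S)-1-methoxy-1-oxopropan-2-yl]-2-methylphenyl}-3-oxopentanoate, with C11 already set and the phenol released from a benzyl ether only at the end.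

Key step: step 9

Remarks
- Locants: ring A = C1–C5, C10; ring B = C5–C10; C11 = side-chain CH. By CIP analysis the target is (3R,4S,5S,10S,11S): 3-OAng, 4-CO2Me, 5-CH3 and 10-H lie on one face of a cis-decalin. Compounds 17 and 18 carry the matching C4, C5 and C11 configurations, so no structure needed correction.
- An ortho-hydroxyaryl propanoate such as 17 can lactonise to a benzofuran-2(3H)-one whose C11–H is very acidic. The phenol is therefore carried as a benzyl ether, strong base is avoided once C11 is set, and 17 is oxidised as soon as it is formed.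
- Homogeneous hydroxyl- or ester-directed hydrogenation is not relied on for C9=C10: the C3 oxygen lies across ring A from C10, and both ester carbonyls sit beside C6=C7.
- Compounds 1, 4, 11, 13, 21 and the chiral iodoarene of step 9 are assumed to be purchasable.

Step 1
Reactants: 1 3-bromo-4-methylphenol
Product: 2 5-bromo-2-iodo-4-methylphenol
Conditions: NIS (1.05 equiv), TsOH·H2O (10 mol %), MeCN, 0 °C to rt
Reagents that add atoms: N-iodosuccinimide, O=C1CCC(=O)N1I
Why: Electrophilic aromatic iodination of a phenol, in which the para position is blocked by the methyl group and, of the two ortho positions, the one para to bromine (future C7) is open while the other (future C9) is wedged between OH and Br.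

Step 2
Reactants: 2 5-bromo-2-iodo-4-methylphenol
Product: 3 1-(benzyloxy)-5-bromo-2-iodo-4-methylbenzene
Conditions: BnBr, K2CO3, DMF, rt
Reagents that add atoms: benzyl bromide, BrCc1ccccc1
Why: Williamson ether synthesis; the benzyl ether tolerates the organomagnesium, ylide, hydroxide and palladium steps and is later removed by neutral hydrogenolysis.

Step 3
Reactants: 3 1-(benzyloxy)-5-bromo-2-iodo-4-methylbenzene; 4 dimethyl oxalate
Product: 6 methyl 2-[2-(benzyloxy)-4-bromo-5-methylphenyl]-2-oxoacetate, via arylmagnesium chloride 5 (not isolated)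
Conditions: iPrMgCl·LiCl, THF, −20 °C; then added to 4 (2 equiv), THF, −78 °C; aq. NH4Cl
Reagents that add atoms: isopropylmagnesium chloride–lithium chloride, CC(C)[Mg]Cl.[Li+].[Cl-] (supplies only the MgCl of intermediate 5)
Why: Iodine–magnesium exchange is much faster at C–I than at C–Br and is assisted by the ortho alkoxy group, and inverse addition of the aryl Grignard reagent to excess oxalate at low temperature stops at the α-keto ester (Grignard acylation).

Step 4
Reactants: 6 methyl 2-[2-(benzyloxy)-4-bromo-5-methylphenyl]-2-oxoacetate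
Product: 8 2-[2-(benzyloxy)-4-bromo-5-methylphenyl]prop-2-enoic acid, via methyl 2-arylacrylate 7 (not isolated)
Conditions: Ph3PCH3Br, KOtBu, THF, 0 °C; then LiOH·H2O, H2O, rt; aq. HCl
Reagents that add atoms: methyltriphenylphosphonium bromide, C[P+](c1ccccc1)(c1ccccc1)c1ccccc1.[Br-]; lithium hydroxide, [Li+].[OH-]
Why: Wittig methylenation of the activated ketone of the aryl glyoxylate gives the 2-arylacrylate, which is saponified in the same flask so that the polymerisable ester is not stored and Ph3PO is left behind on acid–base extraction.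

Step 5
Reactants: 8 2-[2-(benzyloxy)-4-bromo-5-methylphenyl]prop-2-enoic acid
Product: 10 methyl (2S)-2-[2-(benzyloxy)-4-bromo-5-methylphenyl]propanoate, via (S)-2-arylpropanoic acid 9 (not isolated)
Conditions: H2 (100 atm), Ru(OAc)2[(S)-BINAP] (0.5 mol %), MeOH, rt; then H2SO4 (5 mol %), MeOH, 50 °C
Reagents that add atoms: methanol, CO
Why: Ru–BINAP asymmetric hydrogenation of a 2-arylacrylic acid, in which the carboxylate binds ruthenium and one enantioface of the alkene receives hydrogen, sets C11 and by analogy with 2-arylpropenoic acids of the profen class the (S)-ligand should give the (S)-acid (the antipodal ligand is taken should the sense prove opposite), after which acid-catalysed Fischer esterification in the same methanol solution leaves the stereocentre untouched.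

Step 6
Reactants: 10 methyl (2S)-2-[2-(benzyloxy)-4-bromo-5-methylphenyl]propanoate; 11 acrylic acid
Product: 12 (2E)-3-{5-(benzyloxy)-4-[(2S)-1-methoxy-1-oxopropan-2-yl]-2-methylphenyl}prop-2-enoic acid
Conditions: Pd(OAc)2 (5 mol %), P(o-tol)3 (10 mol %), NaOAc, DMAc, 110 °C
Reagents that add atoms: none
Why: Mizoroki–Heck arylation of acrylic acid at the remaining aryl bromide gives the (E)-cinnamic acid, and a carboxylate base is far too weak to deprotonate the α-aryl propanoate centre C11.

Step 7
Reactants: 12 (2E)-3-{5-(benzyloxy)-4-[(2S)-1-methoxy-1-oxopropan-2-yl]-2-methylphenyl}prop-2-enoic acid; 13 potassium methyl malonate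
Product: 16 methyl (4E)-5-{5-(benzyloxy)-4-[(2S)-1-methoxy-1-oxopropan-2-yl]-2-methylphenyl}-3-oxopent-4-enoate, via acylimidazole 14 (not isolated), via acylmalonic half-ester 15 (not isolated)
Conditions: CDI, THF, rt; then 13, MgCl2, Et3N, MeCN, rt; aq. HCl
Reagents that add atoms: 1,1'-carbonyldiimidazole, O=C(n1ccnc1)n1ccnc1 (supplies only the imidazolyl group of intermediate 14)
Why: Activation as the acylimidazole, C-acylation of the magnesium enolate of the malonic half-ester and decarboxylation (Masamune–Brooks β-keto ester synthesis) install C3, C4 and the C4 ester under near-neutral conditions that leave C11 untouched.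

Step 8
Reactants: 16 methyl (4E)-5-{5-(benzyloxy)-4-[(2S)-1-methoxy-1-oxopropan-2-yl]-2-methylphenyl}-3-oxopent-4-enoate
Product: 17 methyl 5-{5-hydroxy-4-[(2S)-1-methoxy-1-oxopropan-2-yl]-2-methylphenyl}-3-oxopentanoate
Conditions: H2 (1 atm), 10% Pd/C, EtOAc, rt
Reagents that add atoms: none
Why: Heterogeneous hydrogenation saturates the styryl enone C=C and hydrogenolyses the benzyl ether in one neutral operation, so the lactonisation-prone ortho-hydroxyaryl propanoate is released only at the point of use.

Step 9
Reactants: 17 methyl 5-{5-hydroxy-4-[(2S)-1-methoxy-1-oxopropan-2-yl]-2-methylphenyl}-3-oxopentanoate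
Product: 18 methyl (1S,8aS)-7-[(2S)-1-methoxy-1-oxopropan-2-yl]-8a-methyl-2,6-dioxo-1,2,3,4,6,8a-hexahydronaphthalene-1-carboxylate
Conditions: (R,R)-2-iodo-1,3-bis[1-(mesitylcarbamoyl)ethoxy]benzene (10 mol %), mCPBA (1.2 equiv), CH2Cl2–HFIP (4:1), −20 °C
Reagents that add atoms: none
Why: Proposed new method: mCPBA oxidises the aryl iodide to a chiral aryl-λ3-iodane (trivalent iodine) that binds the phenol oxygen of 17, and loss of the aryl iodide turns ring B into a phenoxonium-type electrophile whose para carbon C5 is captured by the enol carbon C4 of the β-keto ester, C5 being unable to rearomatise because it keeps its methyl, so that dienone 18 results. The closest known reaction types are the hypervalent-iodine dearomative C–C cyclisation of phenols onto tethered 1,3-dicarbonyl or enol nucleophiles (mostly spiro closures) and the chiral aryl-iodide-catalysed para dearomatisation of unsymmetrical phenols by oxygen nucleophiles. Ring A closes as a six-membered ring (C4, C3, C2, C1, C10, C5) by 6-exo-trig attack of C4 on C5, counted against the C5=C6 bond of the quinoid cation, the C5–C10 bond being shared by both rings. C5 is controlled by the O-bound C2-symmetric iodane, whose lactamide arms should shield one face of the arene while the tether delivers C4 to the other (the catalyst antipode is chosen accordingly), and because C11 is already (S) the C4,C5 bis-epimer is a diastereomer that chromatography removes, while C4 is under thermodynamic control through the β-keto ester enol and should rest with CO2Me equatorial and cis to the axial C5 methyl. The step needs para (C5) over ortho (C9) capture, which the larger para coefficient of the phenoxonium, the cation-stabilising C5 methyl, the blocked C7 and low temperature in a fluorinated alcohol should secure. Phenol 17 is oxidised directly after step 8 so that lactonisation of the ortho-hydroxyaryl propanoate and loss of C11 integrity cannot intervene.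

Step 10
Reactants: 18 methyl (1S,8aS)-7-[(2S)-1-methoxy-1-oxopropan-2-yl]-8a-methyl-2,6-dioxo-1,2,3,4,6,8a-hexahydronaphthalene-1-carboxylate
Product: 19 methyl (1S,2R,8aS)-2-hydroxy-7-[(2S)-1-methoxy-1-oxopropan-2-yl]-8a-methyl-6-oxo-1,2,3,4,6,8a-hexahydronaphthalene-1-carboxylate
Conditions: NaBH4 (1 equiv), MeOH–CH2Cl2 (1:1), −40 °C
Reagents that add atoms: none
Why: Sodium borohydride reduction takes the saturated C3 ketone well before the cross-conjugated C8 carbonyl, and since the β-keto ester epimers interconvert, the one with equatorial CO2Me is reduced by equatorial hydride delivery from the face opposite the syn-axial C5 methyl, which places the C3 hydroxyl axial and cis to both CO2Me and CH3 and fixes C4 (Curtin–Hammett control).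

Step 11
Reactants: 19 methyl (1S,2R,8aS)-2-hydroxy-7-[(2S)-1-methoxy-1-oxopropan-2-yl]-8a-methyl-6-oxo-1,2,3,4,6,8a-hexahydronaphthalene-1-carboxylate
Product: 20 methyl (1S,2R,4aS,8aS)-2-hydroxy-7-[(2S)-1-methoxy-1-oxopropan-2-yl]-8a-methyl-6-oxo-1,2,3,4,4a,5,6,8a-octahydronaphthalene-1-carboxylate
Conditions: H2 (1 atm, stopped after 1 equiv), 5% Pd/C, EtOAc–pyridine (10:1), 0 °C to rt
Reagents that add atoms: none
Why: Heterogeneous catalytic hydrogenation, in which ring A is folded under one face of the flat dienone so that the catalyst binds the face bearing the angular methyl and delivers hydrogen to C10 cis to that methyl (the bias that turns angular-methyl octalones into cis-decalones), while C9=C10 with its unhindered C9 terminus should react before C6=C7, which is flanked by quaternary C5 and the branched C11 substituent.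

Step 12
Reactants: 20 methyl (1S,2R,4aS,8aS)-2-hydroxy-7-[(2S)-1-methoxy-1-oxopropan-2-yl]-8a-methyl-6-oxo-1,2,3,4,4a,5,6,8a-octahydronaphthalene-1-carboxylate; 21 angelic acid
Product: 23 methyl (1S,2R,4aS,8aS)-7-[(2S)-1-methoxy-1-oxopropan-2-yl]-8a-methyl-2-{[(2Z)-2-methylbut-2-enoyl]oxy}-6-oxo-1,2,3,4,4a,5,6,8a-octahydronaphthalene-1-carboxylate, via mixed anhydride 22 (not isolated)
Conditions: 21, 2,4,6-Cl3C6H2COCl, Et3N, toluene, rt; then 20, 70 °C
Reagents that add atoms: 2,4,6-trichlorobenzoyl chloride, O=C(Cl)c1c(Cl)cc(Cl)cc1Cl (supplies only the aroyl group of intermediate 22)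
Why: Yamaguchi esterification through the mixed anhydride acylates the hindered secondary alcohol without a nucleophilic catalyst, which avoids Z-to-E isomerisation of the angelate to the tiglate and keeps the medium mild enough for C11 and the β-acyloxy ester.

Compound list
1 | 3-bromo-4-methylphenol | Cc1ccc(O)cc1Br | starting material
2 | 5-bromo-2-iodo-4-methylphenol | Cc1cc(I)c(O)cc1Br | intermediate
3 | 1-(benzyloxy)-5-bromo-2-iodo-4-methylbenzene | Cc1cc(I)c(OCc2ccccc2)cc1Br | intermediate
4 | dimethyl oxalate | COC(=O)C(=O)OC | starting material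
5 | [2-(benzyloxy)-4-bromo-5-methylphenyl]magnesium chloride | Cc1cc([Mg]Cl)c(OCc2ccccc2)cc1Br | intermediate (not isolated)
6 | methyl 2-[2-(benzyloxy)-4-bromo-5-methylphenyl]-2-oxoacetate | Cc1cc(C(=O)C(=O)OC)c(OCc2ccccc2)cc1Br | intermediate
7 | methyl 2-[2-(benzyloxy)-4-bromo-5-methylphenyl]prop-2-enoate | Cc1cc(C(=C)C(=O)OC)c(OCc2ccccc2)cc1Br | intermediate (not isolated)
8 | 2-[2-(benzyloxy)-4-bromo-5-methylphenyl]prop-2-enoic acid | Cc1cc(C(=C)C(=O)O)c(OCc2ccccc2)cc1Br | intermediate
9 | (2S)-2-[2-(benzyloxy)-4-bromo-5-methylphenyl]propanoic acid | Cc1cc([C@H](C)C(=O)O)c(OCc2ccccc2)cc1Br | intermediate (not isolated)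
10 | methyl (2S)-2-[2-(benzyloxy)-4-bromo-5-methylphenyl]propanoate | Cc1cc([C@H](C)C(=O)OC)c(OCc2ccccc2)cc1Br | intermediate
11 | acrylic acid | C=CC(=O)O | starting material
12 | (2E)-3-{5-(benzyloxy)-4-[(2S)-1-methoxy-1-oxopropan-2-yl]-2-methylphenyl}prop-2-enoic acid | Cc1cc([C@H](C)C(=O)OC)c(OCc2ccccc2)cc1/C=C/C(=O)O | intermediate
13 | potassium methyl malonate (potassium 3-methoxy-3-oxopropanoate) | COC(=O)CC(=O)[O-].[K+] | starting material
14 | methyl (2S)-2-{2-(benzyloxy)-4-[(1E)-3-(imidazol-1-yl)-3-oxoprop-1-en-1-yl]-5-methylphenyl}propanoate | Cc1cc([C@H](C)C(=O)OC)c(OCc2ccccc2)cc1/C=C/C(=O)n1ccnc1 | intermediate (not isolated)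
15 | (4E)-5-{5-(benzyloxy)-4-[(2S)-1-methoxy-1-oxopropan-2-yl]-2-methylphenyl}-2-(methoxycarbonyl)-3-oxopent-4-enoic acid | Cc1cc([C@H](C)C(=O)OC)c(OCc2ccccc2)cc1/C=C/C(=O)C(C(=O)O)C(=O)OC | intermediate (not isolated)
16 | methyl (4E)-5-{5-(benzyloxy)-4-[(2S)-1-methoxy-1-oxopropan-2-yl]-2-methylphenyl}-3-oxopent-4-enoate | Cc1cc([C@H](C)C(=O)OC)c(OCc2ccccc2)cc1/C=C/C(=O)CC(=O)OC | intermediate
17 | methyl 5-{5-hydroxy-4-[(2S)-1-methoxy-1-oxopropan-2-yl]-2-methylphenyl}-3-oxopentanoate (precursor of the key step) | COC(=O)CC(=O)CCc1cc(O)c([C@H](C)C(=O)OC)cc1C | intermediate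
18 | methyl (1S,8aS)-7-[(2S)-1-methoxy-1-oxopropan-2-yl]-8a-methyl-2,6-dioxo-1,2,3,4,6,8a-hexahydronaphthalene-1-carboxylate (C3 ketone, C6=C7 and C9=C10 dienone; 4S,5S,11S) | O=C1CCC2=CC(=O)C([C@H](C)C(=O)OC)=C[C@@]2(C)[C@@H]1C(=O)OC | intermediate
19 | methyl (1S,2R,8aS)-2-hydroxy-7-[(2S)-1-methoxy-1-oxopropan-2-yl]-8a-methyl-6-oxo-1,2,3,4,6,8a-hexahydronaphthalene-1-carboxylate (3-OH, 4-CO2Me and 5-CH3 cis) | O[C@@H]1CCC2=CC(=O)C([C@H](C)C(=O)OC)=C[C@@]2(C)[C@@H]1C(=O)OC | intermediate
20 | methyl (1S,2R,4aS,8aS)-2-hydroxy-7-[(2S)-1-methoxy-1-oxopropan-2-yl]-8a-methyl-6-oxo-1,2,3,4,4a,5,6,8a-octahydronaphthalene-1-carboxylate (cis-decalin, 10-H cis to 5-CH3) | O[C@@H]1CC[C@H]2CC(=O)C([C@H](C)C(=O)OC)=C[C@@]2(C)[C@@H]1C(=O)OC | intermediate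
21 | angelic acid ((2Z)-2-methylbut-2-enoic acid) | C/C=C(/C)C(=O)O | starting material
22 | angelic 2,4,6-trichlorobenzoic anhydride | C/C=C(/C)C(=O)OC(=O)c1c(Cl)cc(Cl)cc1Cl | intermediate (not isolated)
23 | methyl (1S,2R,4aS,8aS)-7-[(2S)-1-methoxy-1-oxopropan-2-yl]-8a-methyl-2-{[(2Z)-2-methylbut-2-enoyl]oxy}-6-oxo-1,2,3,4,4a,5,6,8a-octahydronaphthalene-1-carboxylate (CNP0265265.1) | C/C=C(/C)C(=O)O[C@@H]1CC[C@H]2CC(=O)C([C@H](C)C(=O)OC)=C[C@@]2(C)[C@@H]1C(=O)OC | target

Total step count: 12. Longest linear sequence: 12 steps (1 to 23; the route is fully linear).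

Steps most likely to fail

Step 9. The chiral iodane may fail to differentiate the two faces of C5, may turn over poorly with mCPBA, or the enol may add in part at the open ortho carbon C9 with rearomatisation. The fallback uses known chemistry, sets out from 17 and returns at 18. Phenol 17 is oxidised with stoichiometric PhI(OAc)2 in HFIP at 0 °C (hypervalent-iodine dearomative cyclisation of a phenol onto a tethered 1,3-dicarbonyl, no chiral controller; the fluorinated alcohol favours the free phenoxonium and para capture). This should give 18 together with its C4,C5 bis-epimer, methyl (1R,8aR)-7-[(2S)-1-methoxy-1-oxopropan-2-yl]-8a-methyl-2,6-dioxo-1,2,3,4,6,8a-hexahydronaphthalene-1-carboxylate F1. Because C11 is fixed the two are diastereomers; they are separated by chromatography and F1 is discarded.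

Step 11. Hydrogen uptake may not stop at C9=C10, so that C6=C7 is saturated as well, or the C6=C7 bond may migrate toward C11 on the metal. The fallback sets out from 19 and returns at 20. Exhaustive hydrogenation (H2, 4 atm, Pd/C, EtOAc) should give the saturated cis-fused C8 ketone, the 6,7-dihydro derivative of 20 as C7 epimers F2. Thermodynamic silylation (TMSCl, NaI, Et3N, MeCN) should then give the C7=C8 trimethylsilyl enol ether that also carries a C3 trimethylsilyl ether, the bis(trimethylsilyl) compound F3. Saegusa–Ito oxidation with Pd(OAc)2 in MeCN, with β-hydride loss from C6, re-forms the C6=C7 enone as the C3 trimethylsilyl ether of 20 F4, and aqueous citric acid returns 20.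

Step 10. Hydride may be delivered from the methyl-bearing face or through the other C4 epimer, eroding the C3/C4 relationship, or may reach the C8 carbonyl. The fallback sets out from 18 and returns at 19. It is an enzymatic dynamic reductive kinetic resolution: a ketoreductase panel (NADPH, glucose/glucose dehydrogenase recycling, pH 7 buffer with DMSO) is screened for an enzyme that reduces the rapidly epimerising β-keto ester to the (3R,4S) cis-hydroxy ester. No new compound arises (F0).

Further compounds
F1 | step 9 | methyl (1R,8aR)-7-[(2S)-1-methoxy-1-oxopropan-2-yl]-8a-methyl-2,6-dioxo-1,2,3,4,6,8a-hexahydronaphthalene-1-carboxylate (C4,C5 bis-epimer of 18; 4R,5R,11S) | O=C1CCC2=CC(=O)C([C@H](C)C(=O)OC)=C[C@]2(C)[C@H]1C(=O)OC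
F2 | step 11 | 6,7-dihydro derivative of 20: methyl 2-hydroxy-7-[(2S)-1-methoxy-1-oxopropan-2-yl]-8a-methyl-6-oxodecahydronaphthalene-1-carboxylate, ring centres as in 20, C7 epimers | O[C@@H]1CC[C@H]2CC(=O)C([C@H](C)C(=O)OC)C[C@@]2(C)[C@@H]1C(=O)OC
F3 | step 11 | bis(trimethylsilyl) compound: C3 trimethylsilyl ether and C7=C8 trimethylsilyl enol ether of F2 | C[Si](C)(C)O[C@@H]1CC[C@H]2CC(O[Si](C)(C)C)=C([C@H](C)C(=O)OC)C[C@@]2(C)[C@@H]1C(=O)OC
F4 | step 11 | C3 trimethylsilyl ether of 20 | C[Si](C)(C)O[C@@H]1CC[C@H]2CC(=O)C([C@H](C)C(=O)OC)=C[C@@]2(C)[C@@H]1C(=O)OC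
F0 | step 10 | none | none
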